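**Retrosynthetic overview**

- Feature: each prenyl CH2 is bonded to a ring carbon ortho to a phenol oxygen, C3 beside O4 on ring B and C5' beside O4' on ring A, so each oxygen can carry the C5 unit as a 1,1-dimethylallyl ether and pass it to the neighbouring carbon.
- Disconnections: stipulin 12 ⇒ (O–Si) 2'-O-silyl stipulin 11 ⇒ (C3–CH2 and C5'–CH2, two aromatic Claisen shifts) bis(1,1-dimethylallyl) ether 8 ⇒ (O–Si) 7 ⇒ (two O–C bonds) isoliquiritigenin 4 + carbonate 3 ⇒ alcohol 1.
- Rings: none is formed. Both benzene rings and the E-enone come intact from isoliquiritigenin; the only new skeletal bonds are the two aryl–CH2 bonds.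
- The 2'-O-silyl group breaks the chelate that would send the ring A shift to C3', crowds C3', and blocks flavanone closure during heating.

Key step: step 4

Remark: primed locants and "ring A" mean the ketone-bearing resorcinol ring; unprimed locants and "ring B" mean the styryl ring. Isoliquiritigenin is assumed to be purchasable.

**Route**

Step 1
Reactants: 1 2-methylbut-3-en-2-ol
Product: 3 2-methylbut-3-en-2-yl methyl carbonate, via lithium 2-methylbut-3-en-2-olate 2 (not isolated)
Conditions: n-BuLi, THF, −78 °C; then ClCO2Me, −78 °C to rt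
Reagents that add atoms: methyl chloroformate, COC(=O)Cl
Why: O-acylation of a lithium alkoxide with a chloroformate (carbonate formation) is fast even at a tertiary allylic oxygen and keeps the medium free of acid that would ionise the alcohol.

Step 2
Reactants: 4 isoliquiritigenin; 3 2-methylbut-3-en-2-yl methyl carbonate (2.4 equiv)
Product: 7 (E)-1-[2-hydroxy-4-(2-methylbut-3-en-2-yloxy)phenyl]-3-[4-(2-methylbut-3-en-2-yloxy)phenyl]prop-2-en-1-one, via 4-O-monoether 5 (not isolated), via 4'-O-monoether 6 (not isolated)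
Conditions: Pd(PPh3)4 (5 mol %), THF, 0 °C to rt, stopped once 5 and 6 are consumed
Reagents that add atoms: none
Why: Tsuji–Trost allylic etherification: zerovalent palladium ionises carbonate 3 to a 1,1-dimethyl-π-allyl complex, CO2 and methoxide, the methoxide deprotonates the two free phenols (O4 and O4') and each phenoxide attacks the more substituted allyl terminus under kinetic control at low temperature, while the hydrogen-bonded 2'-hydroxyl, the least acidic and least nucleophilic of the three, should remain untouched.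

Step 3
Reactants: 7 (E)-1-[2-hydroxy-4-(2-methylbut-3-en-2-yloxy)phenyl]-3-[4-(2-methylbut-3-en-2-yloxy)phenyl]prop-2-en-1-one
Product: 8 (E)-1-[4-(2-methylbut-3-en-2-yloxy)-2-(triisopropylsilyloxy)phenyl]-3-[4-(2-methylbut-3-en-2-yloxy)phenyl]prop-2-en-1-one
Conditions: TIPSOTf (1.3 equiv), 2,6-lutidine (3 equiv), CH2Cl2, 0 °C to rt
Reagents that add atoms: triisopropylsilyl trifluoromethanesulfonate, CC(C)[Si](OS(=O)(=O)C(F)(F)F)(C(C)C)C(C)C
Why: Silylation of a phenol with a silyl triflate: the triflate is electrophilic enough to capture the hydrogen-bonded 2'-hydroxyl, the hindered pyridine base traps triflic acid before it can ionise the tertiary allylic ethers, and the ketone has no enolisable hydrogen to be silylated.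

Step 4
Reactants: 8 (E)-1-[4-(2-methylbut-3-en-2-yloxy)-2-(triisopropylsilyloxy)phenyl]-3-[4-(2-methylbut-3-en-2-yloxy)phenyl]prop-2-en-1-one
Product: 11 2'-O-triisopropylsilyl stipulin, via ring B monoprenyl phenol 9 (not isolated), via ring A monoprenyl phenol 10 (not isolated)
Conditions: PhNEt2 (dry, degassed, 0.05 M), 140 °C, Ar, dark
Reagents that add atoms: none
Why: The known reaction type is the aromatic Claisen rearrangement of aryl 1,1-dimethylallyl ethers to ortho-prenylphenols: in each ring a concerted suprafacial [3,3] shift through a chair-like six-centre transition state joins the terminal =CH2 carbon to the ortho ring carbon while the tertiary C–O bond breaks, and enolisation of the ortho-dienone returns the phenol with a linear 3-methylbut-2-enyl group. The two shifts are independent, so monophenols 9 and 10 should both appear before converging on 11; no ring is closed (the six-membered array exists only in the transition state), no stereocentre is made, and the E-enone, the thermodynamic isomer, is not involved. The selectivity needed is C5' over C3' on ring A (on ring B, C3 and C5 are equivalent): the silyl ether removes the O2'–H···O=C hydrogen bond whose bond fixation sends free 2'-hydroxy ketones to C3', the O2' donor meta to the migrating ether favours bonding at the carbon para to it (C5'), and the three isopropyl groups crowd C3'. The gem-dimethyl group weakens the breaking C–O bond, so about 140 °C should suffice, well below the range of the abnormal Claisen pathway. The basic amine solvent keeps the medium free of acid (no ionisation to isoprene, no chroman closure of the new ortho-prenylphenols), and the blocked O2' cannot add to the enone to give a flavanone.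

Step 5
Reactants: 11 2'-O-triisopropylsilyl stipulin
Product: 12 stipulin
Conditions: Bu4NF, AcOH (1:1), THF, 0 °C
Reagents that add atoms: none
Why: Fluoride-induced desilylation: the aryl silyl ether ortho to the carbonyl is a very good leaving group for attack of fluoride at silicon, acetic acid protonates the phenoxide at once so that neither oxa-Michael closure to the flavanone nor base-promoted change at the enone can occur, and the freed 2'-hydroxyl returns to its chelate with the ketone.

**Compound list**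

1 | 2-methylbut-3-en-2-ol | C=CC(C)(C)O | starting material
2 | lithium 2-methylbut-3-en-2-olate | [Li+].[O-]C(C)(C)C=C | intermediate
3 | 2-methylbut-3-en-2-yl methyl carbonate | C=CC(C)(C)OC(=O)OC | intermediate
4 | isoliquiritigenin = (E)-1-(2,4-dihydroxyphenyl)-3-(4-hydroxyphenyl)prop-2-en-1-one | O=C(/C=C/c1ccc(O)cc1)c1ccc(O)cc1O | starting material
5 | (E)-1-(2,4-dihydroxyphenyl)-3-[4-(2-methylbut-3-en-2-yloxy)phenyl]prop-2-en-1-one | C=CC(C)(C)Oc1ccc(/C=C/C(=O)c2ccc(O)cc2O)cc1 | intermediate
6 | (E)-1-[2-hydroxy-4-(2-methylbut-3-en-2-yloxy)phenyl]-3-(4-hydroxyphenyl)prop-2-en-1-one | C=CC(C)(C)Oc1ccc(C(=O)/C=C/c2ccc(O)cc2)c(O)c1 | intermediate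
7 | (E)-1-[2-hydroxy-4-(2-methylbut-3-en-2-yloxy)phenyl]-3-[4-(2-methylbut-3-en-2-yloxy)phenyl]prop-2-en-1-one | C=CC(C)(C)Oc1ccc(/C=C/C(=O)c2ccc(OC(C)(C)C=C)cc2O)cc1 | intermediate
8 | (E)-1-[4-(2-methylbut-3-en-2-yloxy)-2-(triisopropylsilyloxy)phenyl]-3-[4-(2-methylbut-3-en-2-yloxy)phenyl]prop-2-en-1-one | C=CC(C)(C)Oc1ccc(/C=C/C(=O)c2ccc(OC(C)(C)C=C)cc2O[Si](C(C)C)(C(C)C)C(C)C)cc1 | intermediate
9 | (E)-3-[4-hydroxy-3-(3-methylbut-2-enyl)phenyl]-1-[4-(2-methylbut-3-en-2-yloxy)-2-(triisopropylsilyloxy)phenyl]prop-2-en-1-one | CC(C)=CCc1cc(/C=C/C(=O)c2ccc(OC(C)(C)C=C)cc2O[Si](C(C)C)(C(C)C)C(C)C)ccc1O | intermediate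
10 | (E)-1-[4-hydroxy-5-(3-methylbut-2-enyl)-2-(triisopropylsilyloxy)phenyl]-3-[4-(2-methylbut-3-en-2-yloxy)phenyl]prop-2-en-1-one | C=CC(C)(C)Oc1ccc(/C=C/C(=O)c2cc(CC=C(C)C)c(O)cc2O[Si](C(C)C)(C(C)C)C(C)C)cc1 | intermediate
11 | 2'-O-triisopropylsilyl stipulin = (E)-1-[4-hydroxy-5-(3-methylbut-2-enyl)-2-(triisopropylsilyloxy)phenyl]-3-[4-hydroxy-3-(3-methylbut-2-enyl)phenyl]prop-2-en-1-one | CC(C)=CCc1cc(/C=C/C(=O)c2cc(CC=C(C)C)c(O)cc2O[Si](C(C)C)(C(C)C)C(C)C)ccc1O | intermediate
12 | stipulin = (E)-1-[2,4-dihydroxy-5-(3-methylbut-2-enyl)phenyl]-3-[4-hydroxy-3-(3-methylbut-2-enyl)phenyl]prop-2-en-1-one | CC(C)=CCc1cc(/C=C/C(=O)c2cc(CC=C(C)C)c(O)cc2O)ccc1O | target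

**Step count**

Total: 5 steps. Longest linear sequence: 5 steps (1 → 3 → 7 → 8 → 11 → 12); 4 steps from isoliquiritigenin.

**Steps most likely to fail**

1. Step 4 (key step). What may go wrong:
- The ring A shift may deliver the allyl terminus to C3' instead of C5'.
- The tertiary C–O bonds may ionise with loss of isoprene, or the new ortho-prenylphenols may close to chromans.
- Early loss of the silyl group would restore the chelate and its C3' bias.

Fallback: the two prenylated halves are made separately and joined by aldol condensation. It sets out from 3 and 1 and returns at 12.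
- From carbonate 3, 4-hydroxybenzaldehyde is O-alkylated (Pd(PPh3)4, THF, 0 °C) to 4-(2-methylbut-3-en-2-yloxy)benzaldehyde F1.
- A single-ring Claisen shift of F1 (PhNEt2, 140 °C; both ortho carbons equivalent) should give 4-hydroxy-3-(3-methylbut-2-enyl)benzaldehyde F2.
- F2 is protected (MOMCl, i-Pr2NEt, CH2Cl2) as 4-(methoxymethoxy)-3-(3-methylbut-2-enyl)benzaldehyde F3.
- From alcohol 1, Friedel–Crafts prenylation of 2,4-dihydroxyacetophenone (BF3·OEt2, dioxane, rt) gives 1-[2,4-dihydroxy-5-(3-methylbut-2-enyl)phenyl]ethanone F4 after separation from the 3-prenyl isomer. The regiochemistry can be assigned at this cheap stage from the two singlet aromatic protons.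
- F4 is protected at the non-chelated hydroxyl (MOMCl, i-Pr2NEt, CH2Cl2) as 1-[2-hydroxy-4-(methoxymethoxy)-5-(3-methylbut-2-enyl)phenyl]ethanone F5.
- Claisen–Schmidt condensation of F3 with F5 (KOH, EtOH/H2O, rt) should give (E)-1-[2-hydroxy-4-(methoxymethoxy)-5-(3-methylbut-2-enyl)phenyl]-3-[4-(methoxymethoxy)-3-(3-methylbut-2-enyl)phenyl]prop-2-en-1-one F6.
- Brief treatment of F6 with HCl in MeOH (rt) removes both acetals and gives stipulin 12.

2. Step 2. What may go wrong:
- The product ethers may be re-ionised by palladium and drift from the branched to the linear prenyl ethers.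
- The alkylation may stop short or spill over among the three hydroxyls.

Fallback: the tertiary ethers are made by a path that cannot transpose. It sets out from 4 and returns at 7.
- Isoliquiritigenin 4 is alkylated with 3-chloro-3-methylbut-1-yne (CuCl2 cat., DBU, MeCN, 0 °C) to (E)-1-[2-hydroxy-4-(2-methylbut-3-yn-2-yloxy)phenyl]-3-[4-(2-methylbut-3-yn-2-yloxy)phenyl]prop-2-en-1-one F7.
- Semi-hydrogenation of F7 (H2, 1 atm, Pd/CaCO3 poisoned with Pb(OAc)2, quinoline, EtOAc, monitored to stop at the alkene) reduces both terminal alkynes to vinyl groups and gives 7.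

3. Step 3. What may go wrong:
- Silylation of the hydrogen-bonded hydroxyl may be slow.
- Meanwhile the silyl triflate, or adventitious triflic acid, may ionise the tertiary allylic ethers.

Fallback: O2' is blocked by alkylation under basic conditions instead. It sets out from 7 and returns at 12.
- 7 is deprotonated and alkylated (NaH, MOMCl, THF/DMF, 0 °C) to (E)-1-[2-(methoxymethoxy)-4-(2-methylbut-3-en-2-yloxy)phenyl]-3-[4-(2-methylbut-3-en-2-yloxy)phenyl]prop-2-en-1-one F8.
- The same double Claisen shift on F8 (PhNEt2, 140 °C; the O2' alkoxy donor likewise directs to C5') should give (E)-1-[4-hydroxy-2-(methoxymethoxy)-5-(3-methylbut-2-enyl)phenyl]-3-[4-hydroxy-3-(3-methylbut-2-enyl)phenyl]prop-2-en-1-one F9.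
- Mild acid (HCl, MeOH, rt) cleaves the acetal ortho to the carbonyl and gives stipulin 12.

**Further compounds**

F1 | step 4 | 4-(2-methylbut-3-en-2-yloxy)benzaldehyde | C=CC(C)(C)Oc1ccc(C=O)cc1
F2 | step 4 | 4-hydroxy-3-(3-methylbut-2-enyl)benzaldehyde | CC(C)=CCc1cc(C=O)ccc1O
F3 | step 4 | 4-(methoxymethoxy)-3-(3-methylbut-2-enyl)benzaldehyde | COCOc1ccc(C=O)cc1CC=C(C)C
F4 | step 4 | 1-[2,4-dihydroxy-5-(3-methylbut-2-enyl)phenyl]ethanone | CC(=O)c1cc(CC=C(C)C)c(O)cc1O
F5 | step 4 | 1-[2-hydroxy-4-(methoxymethoxy)-5-(3-methylbut-2-enyl)phenyl]ethanone | CC(=O)c1cc(CC=C(C)C)c(OCOC)cc1O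
F6 | step 4 | (E)-1-[2-hydroxy-4-(methoxymethoxy)-5-(3-methylbut-2-enyl)phenyl]-3-[4-(methoxymethoxy)-3-(3-methylbut-2-enyl)phenyl]prop-2-en-1-one | COCOc1ccc(/C=C/C(=O)c2cc(CC=C(C)C)c(OCOC)cc2O)cc1CC=C(C)C
F7 | step 2 | (E)-1-[2-hydroxy-4-(2-methylbut-3-yn-2-yloxy)phenyl]-3-[4-(2-methylbut-3-yn-2-yloxy)phenyl]prop-2-en-1-one | C#CC(C)(C)Oc1ccc(/C=C/C(=O)c2ccc(OC(C)(C)C#C)cc2O)cc1
F8 | step 3 | (E)-1-[2-(methoxymethoxy)-4-(2-methylbut-3-en-2-yloxy)phenyl]-3-[4-(2-methylbut-3-en-2-yloxy)phenyl]prop-2-en-1-one | C=CC(C)(C)Oc1ccc(/C=C/C(=O)c2ccc(OC(C)(C)C=C)cc2OCOC)cc1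
F9 | step 3 | (E)-1-[4-hydroxy-2-(methoxymethoxy)-5-(3-methylbut-2-enyl)phenyl]-3-[4-hydroxy-3-(3-methylbut-2-enyl)phenyl]prop-2-en-1-one | CC(C)=CCc1cc(/C=C/C(=O)c2cc(CC=C(C)C)c(O)cc2OCOC)ccc1O
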